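**Retrosynthetic overview**

1. The target is cut at the bridge CH2–C6 bond of the triketone ring. This gives the enantiopure acetyl-triketone 15 and the chromene Mannich base 22 (an ortho-quinone methide donor); the chromene comes from butanoylphloroglucinol and 3-methylbut-2-enal.
2. The triketone ring is made by a two-carbon ring expansion of a 3-aminocyclobutenone with diketene. Ring atoms C3, C4, C5 and C6 are a latent cyclobutane-1,3-dione. Ring atoms C1 and C2, with the acetyl group, are an acetoacetyl unit. Bonds C6–C1 and C2–C3 are made, and the old four-ring bond C3–C6 is cut.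
3. The enabling feature is that the quaternary carbon C4 lies between two carbonyl-derived carbons (C3, C5) and never has to react. As C2 of a 2,2-disubstituted cyclobutane-1,3-dione it is prochiral, and a desymmetrising enaminone formation makes it the stereocentre before the expansion.
4. The four-membered ring comes from a [2+2] cycloaddition of geranyl(methyl)ketene with ethoxyethyne; the ketene comes from propanoic acid and geranyl bromide.
5. Ring order: cyclobutenone, then the six-membered triketone ring by expansion; separately the pyran ring on the acylphloroglucinol; union of the two halves last.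

Key step: step 6

Assumption: β-di- and tricarbonyl compounds are drawn as one of their rapidly interconverting enol forms, and descriptors refer to the drawn form; "geranyl" means (2E)-3,7-dimethylocta-2,6-dien-1-yl.
Assumption: the catalyst enantiomer in step 5 that gives the 4R enaminone is identified in a first run with both antipodes; the sense of induction cannot be predicted here.

**Step 1**
Reactants: 1 propanoic acid; 2 geranyl bromide [(2E)-1-bromo-3,7-dimethylocta-2,6-diene]
Product: 3 racemic (4E)-2,5,9-trimethyldeca-4,8-dienoic acid
Conditions: LiN(iPr)2 (2.2 equiv), THF/DMPU, 0 °C; then 2, 0 °C to rt; 1 M HCl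
Reagents that add atoms: none
Why: C-alkylation of the propanoate dianion (enediolate) with the allylic bromide is a standard SN2 reaction that keeps the E alkene; the new stereocentre forms racemic and is erased at the ketene stage.

**Step 2**
Reactants: 3 racemic (4E)-2,5,9-trimethyldeca-4,8-dienoic acid
Product: 4 racemic (4E)-2,5,9-trimethyldeca-4,8-dienoyl chloride
Conditions: (COCl)2 (1.2 equiv), N,N-dimethylformamide (cat.), CH2Cl2, 0 °C to rt, N2 sweep; concentrate
Reagents that add atoms: oxalyl chloride (ClC(=O)C(Cl)=O)
Why: Acid chloride formation through the chloroiminium (Vilsmeier-type) intermediate should be mild enough for the two trisubstituted alkenes if the HCl is swept out cold.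

**Step 3**
Reactants: 4 racemic (4E)-2,5,9-trimethyldeca-4,8-dienoyl chloride; 5 ethoxyethyne
Product: 7 racemic 3-ethoxy-4-geranyl-4-methylcyclobut-2-en-1-one, via geranyl(methyl)ketene 6 (not isolated)
Conditions: Et3N (1.5 equiv), 5 (2 equiv, solution in hexanes), MeCN, rt to 45 °C
Reagents that add atoms: none
Why: Dehydrochlorination gives the dialkylketene, which should undergo the regioselective ketene–ynol ether [2+2] cycloaddition (ketene carbonyl carbon to the alkyne CH, ketene α-carbon to the C–OEt carbon); the quaternary centre forms racemic, which does not matter because step 4 makes it prochiral.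

**Step 4**
Reactants: 7 racemic 3-ethoxy-4-geranyl-4-methylcyclobut-2-en-1-one
Product: 8 2-geranyl-2-methylcyclobutane-1,3-dione (achiral, C2 prochiral)
Conditions: 1 M aq. HCl, THF, rt
Reagents that add atoms: water (O)
Why: Acid hydrolysis of the vinylogous ester (addition–elimination of water at C3) should give the Cs-symmetric dione with two enantiotopic carbonyl groups; cold dilute acid leaves the geranyl alkenes alone.

**Step 5**
Reactants: 8 2-geranyl-2-methylcyclobutane-1,3-dione; 9 4-methoxyaniline
Product: 10 (4R)-4-geranyl-3-[(4-methoxyphenyl)amino]-4-methylcyclobut-2-en-1-one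
Conditions: 9 (1.05 equiv), 3,3'-bis(2,4,6-triisopropylphenyl)-1,1'-binaphthalene-2,2'-diyl hydrogen phosphate (5 mol%, enantiomer chosen to give the 4R product), 5 Å molecular sieves, toluene, 0 °C to rt
Reagents that add atoms: none
Why: Chiral-phosphoric-acid-catalysed desymmetrising carbonyl–amine condensation of a 2,2-disubstituted cyclobutane-1,3-dione: the amine adds to one enantiotopic C=O inside the chiral hydrogen-bonded ion pair and dehydration gives the vinylogous amide, so the catalyst enantiomer fixes the quaternary carbon as R.

**Step 6**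
Reactants: 10 (4R)-4-geranyl-3-[(4-methoxyphenyl)amino]-4-methylcyclobut-2-en-1-one; 11 diketene (4-methylideneoxetan-2-one)
Product: 14 (4R)-2-acetyl-4-geranyl-3-hydroxy-5-[(4-methoxyphenyl)amino]-4-methylcyclohexa-2,5-dien-1-one, via C-acetoacetyl cyclobutenone 12 (not isolated), via open-chain enaminone ester 13 (not isolated)
Conditions: 11 (1.3 equiv, slow addition), 4-(dimethylamino)pyridine (5 mol%), CH2Cl2, 0 °C to rt; then Mg(OMe)2 (3 equiv), MeOH, rt to 45 °C; 1 M HCl work-up
Reagents that add atoms: none
Why: Proposed new method: the enaminone α-carbon C2 of 10 is C-acylated by diketene to give 12; Mg(OMe)2 then chelates the ring C1=O and the side-chain C=O, methoxide adds to the strained ring carbonyl C1, and the adduct fragments across C1–C2 (retro-Claisen) to the open-chain ester 13, whose magnesium β-diketonate carbon (the former CH2 of diketene) attacks the new ester in a Claisen condensation, so the two diketene carbons end up between C1 and C2 and the four-membered ring becomes the six-membered acetyl-triketone ring in one flask. The closest known reaction types are the alkoxide retro-Claisen opening of 2-acylcyclobutanones to 5-oxo esters and the magnesium-methoxide-mediated Claisen cyclisation of 3,5,7-tricarbonyl esters to acylphloroglucinols; joining them into a two-carbon ring expansion of a 3-aminocyclobutenone is new. The six-membered ring closes by a 6-exo-trig C-acylation (carbanion on ester carbonyl, loss of methoxide), driven by release of ring strain and formation of the triacylmethane anion. No stereocentre is formed: the quaternary carbon keeps all four bonds throughout, so its configuration comes unchanged from 10, provided the cyclobutenone stays below about 50 °C until it is opened, since a reversible electrocyclic opening to a vinylketene would racemise it. The step needs C- rather than N-acylation (N-acetoacetyl material should be returned to 10 by methoxide), cleavage of C1–C2 rather than C1–C4 (only the former gives a carbanion stabilised as a vinylogous amide and β-diketonate), and Claisen rather than aldol closure (the nitrogen keeps its carbon at the unreactive vinylogous-amide level, which blocks the aldol–aromatisation path, and the enamine double bond of 13 equilibrates through the imine tautomer to the geometry that can close).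

**Step 7**
Reactants: 14 (4R)-2-acetyl-4-geranyl-3-hydroxy-5-[(4-methoxyphenyl)amino]-4-methylcyclohexa-2,5-dien-1-one
Product: 15 (4R)-2-acetyl-4-geranyl-3,5-dihydroxy-4-methylcyclohexa-2,5-dien-1-one
Conditions: 1 M aq. HCl/THF (1:1), rt to 40 °C; extraction from the acidic phase
Reagents that add atoms: water (O)
Why: Acid hydrolysis of a vinylogous amide (water adds to the protonated enaminone, the arylammonium ion leaves into the aqueous phase) should give the free β-triketone; the configuration is now held by the acetyl group on one side of the quaternary carbon, and dilute acid at or below 40 °C should not protonate the geranyl alkenes.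

**Step 8**
Reactants: 16 phloroglucinol (benzene-1,3,5-triol); 17 butanoyl chloride
Product: 18 1-(2,4,6-trihydroxyphenyl)butan-1-one
Conditions: AlCl3 (3.5 equiv), PhNO2/CH2Cl2, 0 °C to 50 °C; ice/HCl
Reagents that add atoms: none
Why: Friedel–Crafts C-acylation of the electron-rich triol stops at monoacylation because the aluminium-chelated aryl ketone is deactivated.

**Step 9**
Reactants: 18 1-(2,4,6-trihydroxyphenyl)butan-1-one; 19 3-methylbut-2-enal
Product: 20 1-(5,7-dihydroxy-2,2-dimethyl-2H-chromen-6-yl)butan-1-one
Conditions: 19 (1.1 equiv), pyridine, 110 °C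
Reagents that add atoms: none
Why: Knoevenagel-type condensation at a ring carbon, dehydration to an ortho-quinone methide and oxa-6π electrocyclisation (formal [3+3] chromene annulation); the non-chelated hydroxyl para to the acyl group should close the pyran preferentially, and the 8-acyl isomer and any bis-pyran are removed by chromatography.

**Step 10**
Reactants: 20 1-(5,7-dihydroxy-2,2-dimethyl-2H-chromen-6-yl)butan-1-one; 21 bis(dimethylamino)methane
Product: 22 1-{8-[(dimethylamino)methyl]-5,7-dihydroxy-2,2-dimethyl-2H-chromen-6-yl}butan-1-one
Conditions: 21 (1.2 equiv), 1,4-dioxane, rt to 50 °C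
Reagents that add atoms: none
Why: Mannich aminomethylation: the acidic phenol converts the aminal into the iminium ion, which attacks C8, the only free aromatic carbon.

**Step 11**
Reactants: 15 (4R)-2-acetyl-4-geranyl-3,5-dihydroxy-4-methylcyclohexa-2,5-dien-1-one; 22 1-{8-[(dimethylamino)methyl]-5,7-dihydroxy-2,2-dimethyl-2H-chromen-6-yl}butan-1-one
Product: 24 target CNP0203748.1 [(4R)-2-acetyl-6-[(6-butanoyl-5,7-dihydroxy-2,2-dimethyl-2H-chromen-8-yl)methyl]-4-geranyl-3,5-dihydroxy-4-methylcyclohexa-2,5-dien-1-one], via ortho-quinone methide 23 (not isolated)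
Conditions: 1,4-dioxane, 90 °C, Ar
Reagents that add atoms: none
Why: The acidic triketone protonates the Mannich base, dimethylamine is eliminated to the ortho-quinone methide, and the enol carbon C6 of 15 (its only free ring position) adds in a Michael reaction, the usual way to join the halves of methylene-bridged acylphloroglucinol dimers; the quaternary stereocentre is not involved.

**Compound list**

1 | propanoic acid | CCC(=O)O | starting material
2 | geranyl bromide, (2E)-1-bromo-3,7-dimethylocta-2,6-diene | BrC/C=C(\C)CCC=C(C)C | starting material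
3 | racemic (4E)-2,5,9-trimethyldeca-4,8-dienoic acid | CC(C/C=C(\C)CCC=C(C)C)C(=O)O | intermediate
4 | racemic (4E)-2,5,9-trimethyldeca-4,8-dienoyl chloride | CC(C/C=C(\C)CCC=C(C)C)C(Cl)=O | intermediate
5 | ethoxyethyne | CCOC#C | starting material
6 | geranyl(methyl)ketene, (4E)-2,5,9-trimethyldeca-1,4,8-trien-1-one | CC(C/C=C(\C)CCC=C(C)C)=C=O | intermediate (not isolated)
7 | racemic 3-ethoxy-4-geranyl-4-methylcyclobut-2-en-1-one | CCOC1=CC(=O)C1(C)C/C=C(\C)CCC=C(C)C | intermediate
8 | 2-geranyl-2-methylcyclobutane-1,3-dione | CC1(C/C=C(\C)CCC=C(C)C)C(=O)CC1=O | intermediate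
9 | 4-methoxyaniline | COc1ccc(N)cc1 | starting material
10 | (4R)-4-geranyl-3-[(4-methoxyphenyl)amino]-4-methylcyclobut-2-en-1-one | O=C1C=C(Nc2ccc(OC)cc2)[C@@]1(C)C/C=C(\C)CCC=C(C)C | intermediate
11 | diketene, 4-methylideneoxetan-2-one | C=C1CC(=O)O1 | starting material
12 | (4R)-4-geranyl-3-[(4-methoxyphenyl)amino]-4-methyl-2-(3-oxobutanoyl)cyclobut-2-en-1-one | CC(=O)CC(=O)C1=C(Nc2ccc(OC)cc2)[C@@](C)(C/C=C(\C)CCC=C(C)C)C1=O | intermediate (not isolated)
13 | methyl (2R,3Z)-2-geranyl-3-[(4-methoxyphenyl)amino]-2-methyl-5,7-dioxooct-3-enoate | COC(=O)[C@](C)(C/C=C(\C)CCC=C(C)C)/C(Nc1ccc(OC)cc1)=C/C(=O)CC(C)=O | intermediate (not isolated)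
14 | (4R)-2-acetyl-4-geranyl-3-hydroxy-5-[(4-methoxyphenyl)amino]-4-methylcyclohexa-2,5-dien-1-one | CC(=O)C1=C(O)[C@](C)(C/C=C(\C)CCC=C(C)C)C(Nc2ccc(OC)cc2)=CC1=O | intermediate
15 | (4R)-2-acetyl-4-geranyl-3,5-dihydroxy-4-methylcyclohexa-2,5-dien-1-one | CC(=O)C1=C(O)[C@](C)(C/C=C(\C)CCC=C(C)C)C(O)=CC1=O | intermediate
16 | phloroglucinol | Oc1cc(O)cc(O)c1 | starting material
17 | butanoyl chloride | CCCC(Cl)=O | starting material
18 | 1-(2,4,6-trihydroxyphenyl)butan-1-one | CCCC(=O)c1c(O)cc(O)cc1O | intermediate
19 | 3-methylbut-2-enal | CC(C)=CC=O | starting material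
20 | 1-(5,7-dihydroxy-2,2-dimethyl-2H-chromen-6-yl)butan-1-one | CCCC(=O)c1c(O)cc2OC(C)(C)C=Cc2c1O | intermediate
21 | bis(dimethylamino)methane | CN(C)CN(C)C | starting material
22 | 1-{8-[(dimethylamino)methyl]-5,7-dihydroxy-2,2-dimethyl-2H-chromen-6-yl}butan-1-one | CCCC(=O)c1c(O)c(CN(C)C)c2OC(C)(C)C=Cc2c1O | intermediate
23 | 6-butanoyl-5-hydroxy-2,2-dimethyl-8-methylidene-2H-chromen-7(8H)-one (ortho-quinone methide) | CCCC(=O)C1=C(O)C2=C(OC(C)(C)C=C2)C(=C)C1=O | intermediate (not isolated)
24 | CNP0203748.1, (4R)-2-acetyl-6-[(6-butanoyl-5,7-dihydroxy-2,2-dimethyl-2H-chromen-8-yl)methyl]-4-geranyl-3,5-dihydroxy-4-methylcyclohexa-2,5-dien-1-one | CCCC(=O)c1c(O)c2c(c(CC3=C(O)[C@@](C)(C/C=C(\C)CCC=C(C)C)C(O)=C(C(C)=O)C3=O)c1O)OC(C)(C)C=C2 | target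

**Step count and risks**

Total steps: 11. Longest linear sequence: 8 (steps 1 to 7, then step 11).

Step 6 (bears the label). The ring carbonyl is part of a vinylogous amide and may add methoxide too slowly, so that the acetoacetyl chain is lost or closes through nitrogen first; the open-chain ester may also close through oxygen instead of carbon. The fallback sets out from 10 and comes back at 14, using three separate reactions of known type. Compound 10 is C-acetoacetylated with diketene and 12 is isolated. The four-membered ring is then cleaved on purpose with NaOMe (1.1 equiv) in MeOH at 0 °C, the alkoxide retro-Claisen opening known for 2-acylcyclobutanones, and the open-chain ester 13 is isolated. The six-membered ring is closed separately by a Dieckmann-type Claisen condensation with KOtBu in THF to give 14. This fallback makes no compound outside the list (F0).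

Step 5. The catalyst may discriminate poorly between the two enantiotopic carbonyl groups (methyl against a primary allylic chain on the prochiral carbon), and the acidic dione may drive a racemic background condensation. The fallback sets out from 8 and comes back at 15, replacing catalysis by a covalent auxiliary. Compound 8 is condensed with (S)-1-phenylethylamine (toluene, molecular sieves, rt) to two diastereomeric enaminones, which are separated by chromatography or crystallisation. The wanted one is (4R)-4-geranyl-4-methyl-3-{[(1S)-1-phenylethyl]amino}cyclobut-2-en-1-one F1. The unwanted (4S)-4-geranyl-4-methyl-3-{[(1S)-1-phenylethyl]amino}cyclobut-2-en-1-one F2 is hydrolysed back to 8 with dilute acid and recycled. F1 is taken through the protocol of step 6, via the C-acetoacetyl cyclobutenone F3 and the open-chain ester F4, to (4R)-2-acetyl-4-geranyl-3-hydroxy-4-methyl-5-{[(1S)-1-phenylethyl]amino}cyclohexa-2,5-dien-1-one F5. Acid hydrolysis as in step 7 then gives 15.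

Step 9. Regioselectivity between the two hydroxyl groups that can close the pyran ring may be poor, and a second annulation may give a bis-pyran. The fallback sets out from 18 and comes back at 20, fixing the ring oxygen before the ring is made. The most acidic, non-chelated 4-hydroxyl of 18 is O-alkylated with 3-chloro-3-methylbut-1-yne (K2CO3, KI, CuCl2·2H2O cat., acetone, rt to 50 °C) to 1-{2,6-dihydroxy-4-[(2-methylbut-3-yn-2-yl)oxy]phenyl}butan-1-one F6. Heating F6 in xylene at 140 °C should bring about aromatic Claisen rearrangement, 1,5-hydrogen shift and oxa-6π closure to 20, with the pyran oxygen para to the acyl group.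

**Further compounds**

F0 | step 6 | none | none
F1 | step 5 | (4R)-4-geranyl-4-methyl-3-{[(1S)-1-phenylethyl]amino}cyclobut-2-en-1-one | O=C1C=C(N[C@@H](C)c2ccccc2)[C@@]1(C)C/C=C(\C)CCC=C(C)C
F2 | step 5 | (4S)-4-geranyl-4-methyl-3-{[(1S)-1-phenylethyl]amino}cyclobut-2-en-1-one | O=C1C=C(N[C@@H](C)c2ccccc2)[C@]1(C)C/C=C(\C)CCC=C(C)C
F3 | step 5 | (4R)-4-geranyl-4-methyl-2-(3-oxobutanoyl)-3-{[(1S)-1-phenylethyl]amino}cyclobut-2-en-1-one | CC(=O)CC(=O)C1=C(N[C@@H](C)c2ccccc2)[C@@](C)(C/C=C(\C)CCC=C(C)C)C1=O
F4 | step 5 | methyl (2R,3Z)-2-geranyl-2-methyl-5,7-dioxo-3-{[(1S)-1-phenylethyl]amino}oct-3-enoate | COC(=O)[C@](C)(C/C=C(\C)CCC=C(C)C)/C(N[C@@H](C)c1ccccc1)=C/C(=O)CC(C)=O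
F5 | step 5 | (4R)-2-acetyl-4-geranyl-3-hydroxy-4-methyl-5-{[(1S)-1-phenylethyl]amino}cyclohexa-2,5-dien-1-one | CC(=O)C1=C(O)[C@](C)(C/C=C(\C)CCC=C(C)C)C(N[C@@H](C)c2ccccc2)=CC1=O
F6 | step 9 | 1-{2,6-dihydroxy-4-[(2-methylbut-3-yn-2-yl)oxy]phenyl}butan-1-one | CCCC(=O)c1c(O)cc(OC(C)(C)C#C)cc1O
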